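**Strategy.** Everything rests on disconnecting C8–C9 of the eleven-membered ring, numbered C1 (methyl-bearing alkene carbon next to the CH2 chain), C2, C3, C4 (ester carbinol), C5(Me)=C6, C7 (free carbinol), C8 (CMe2), C9–C11. Because gem-dimethyl C8 sits between carbinol C7 and the unfunctionalised C9–C11 chain, it can be unveiled as a tertiary radical from a C8 carboxylic acid. In one operation this radical forms after loss of CO2, attacks C9 of a 2-sulfonyl alkene, and so creates the quaternary carbon and the ring. The cyclisation substrate is an open-chain (4R,7R) E,E-diene with an N-acyloxyphthalimide on C8, a 2-(phenylsulfonyl)allyl terminus (C9–C11), a C4 PMB ether and a C7 silyl ether.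

Key step: step 15

Remark: the ring numbering above is used for every intermediate. The C10 centre of the sulfone-bearing intermediates is an unassigned mixture of epimers (it ends as CH2). (S)-Pantolactone and (+)-B-allyldiisopinocampheylborane are taken as purchased materials. The carboxyl carbon is carried as a silyl-protected neopentyl alcohol and oxidised only after the vinyl sulfone is in place, so that this base-sensitive group never meets an ester hydrolysis. The cyclisation substrate and its product carry the same descriptors as the target (4R, 7R, both ring alkenes E).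

**Route**

Step 1
Reactants: 1 (S)-pantolactone
Product: 2 (2S)-2,4-dihydroxy-N-methoxy-N,3,3-trimethylbutanamide
Conditions: MeNH(OMe)·HCl, AlMe3, CH2Cl2, 0 °C to rt; crude used directly
Reagents that add atoms: N,O-dimethylhydroxylamine hydrochloride, CNOC.Cl
Why: Weinreb aminolysis of the lactone by the aluminium amide formed in situ opens the ring without breaking any bond at the carbinol carbon, so the (S) centre of pantolactone is carried on as the future C7.

Step 2
Reactants: 2 (2S)-2,4-dihydroxy-N-methoxy-N,3,3-trimethylbutanamide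
Product: 3 (2S)-2,4-bis(tert-butyldimethylsilyloxy)-N-methoxy-N,3,3-trimethylbutanamide
Conditions: TBSOTf, 2,6-lutidine, CH2Cl2, 0 °C
Reagents that add atoms: tert-butyldimethylsilyl trifluoromethanesulfonate, CC(C)(C)[Si](C)(C)OS(=O)(=O)C(F)(F)F
Why: Silylation with a silyl triflate and a hindered pyridine base protects both the primary and the hindered α-hydroxyl group without epimerizing the centre next to the amide.

Step 3
Reactants: 3 (2S)-2,4-bis(tert-butyldimethylsilyloxy)-N-methoxy-N,3,3-trimethylbutanamide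
Product: 4 (2S)-2,4-bis(tert-butyldimethylsilyloxy)-3,3-dimethylbutanal
Conditions: i-Bu2AlH, THF, −78 °C; aqueous work-up
Reagents that add atoms: none
Why: Hydride reduction of a Weinreb amide stops at the chelated tetrahedral aluminate, which releases the aldehyde only on work-up, so over-reduction and epimerization of the α-silyloxy centre are avoided.

Step 4
Reactants: 4 (2S)-2,4-bis(tert-butyldimethylsilyloxy)-3,3-dimethylbutanal; 5 2-(triphenylphosphoranylidene)propanal
Product: 6 (2E,4R)-4,6-bis(tert-butyldimethylsilyloxy)-2,5,5-trimethylhex-2-enal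
Conditions: toluene, 90 °C
Reagents that add atoms: none
Why: Wittig olefination with a formyl-stabilized ylide under neutral conditions gives the E 2-methylenal (the future C5=C6 with C4 as the aldehyde) by reversible oxaphosphetane formation, and the unchanged carbinol centre is now described as R only because the CIP priorities change.

Step 5
Reactants: 6 (2E,4R)-4,6-bis(tert-butyldimethylsilyloxy)-2,5,5-trimethylhex-2-enal; 7 (+)-B-allyldiisopinocampheylborane (reagent derived from (−)-α-pinene, pentane solution)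
Product: 9 (4R,5E,7R)-7,9-bis(tert-butyldimethylsilyloxy)-5,8,8-trimethylnona-1,5-dien-4-ol, via diisopinocampheylborinate ester 8 (not isolated)
Conditions: Et2O, −78 °C; then NaOH, H2O2, 0 °C to rt
Reagents that add atoms: none
Why: Brown allylboration through a chair six-membered transition state delivers the allyl group from the reagent derived from (−)-α-pinene to the Re face of the aldehyde, which sets C4 as R under reagent control because the C7 centre is remote, and alkaline peroxide then cleaves the borinate.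

Step 6
Reactants: 9 (4R,5E,7R)-7,9-bis(tert-butyldimethylsilyloxy)-5,8,8-trimethylnona-1,5-dien-4-ol
Product: 10 (4R,5E,7R)-7,9-bis(tert-butyldimethylsilyloxy)-4-(4-methoxybenzyloxy)-5,8,8-trimethylnona-1,5-diene
Conditions: NaH, PMBCl, n-Bu4NI (cat.), THF/DMF, 0 °C to rt
Reagents that add atoms: 4-methoxybenzyl chloride, COc1ccc(CCl)cc1
Why: Williamson etherification of the sodium alkoxide with the benzylic chloride (iodide catalysis) protects O4, and no silyl group is within reach of the alkoxide for migration.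

Step 7
Reactants: 10 (4R,5E,7R)-7,9-bis(tert-butyldimethylsilyloxy)-4-(4-methoxybenzyloxy)-5,8,8-trimethylnona-1,5-diene; 11 methacrolein
Product: 12 (2E,5R,6E,8R)-8,10-bis(tert-butyldimethylsilyloxy)-5-(4-methoxybenzyloxy)-2,6,9,9-tetramethyldeca-2,6-dienal
Conditions: second-generation Hoveyda–Grubbs catalyst [RuCl2(SIMes)(=CH-C6H4-2-O-i-Pr)] (5 mol%), methacrolein (10 equiv), CH2Cl2, 40 °C
Reagents that add atoms: none
Why: Olefin cross-metathesis of the unhindered terminal alkene with methacrolein gives the conjugated trisubstituted enal as the thermodynamically preferred E isomer (C1=C2 with C11 as aldehyde), while the hindered trisubstituted C5=C6 bond does not engage the ruthenium carbene.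

Step 8
Reactants: 12 (2E,5R,6E,8R)-8,10-bis(tert-butyldimethylsilyloxy)-5-(4-methoxybenzyloxy)-2,6,9,9-tetramethyldeca-2,6-dienal
Product: 13 (2E,5R,6E,8R)-8,10-bis(tert-butyldimethylsilyloxy)-5-(4-methoxybenzyloxy)-2,6,9,9-tetramethyldeca-2,6-dien-1-ol
Conditions: NaBH4, CeCl3·7H2O, MeOH, 0 °C
Reagents that add atoms: none
Why: Luche reduction adds hydride 1,2 to the enal only, giving the allylic alcohol at C11 without touching alkenes or ethers.

Step 9
Reactants: 13 (2E,5R,6E,8R)-8,10-bis(tert-butyldimethylsilyloxy)-5-(4-methoxybenzyloxy)-2,6,9,9-tetramethyldeca-2,6-dien-1-ol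
Product: 14 (2E,5R,6E,8R)-1-bromo-8,10-bis(tert-butyldimethylsilyloxy)-5-(4-methoxybenzyloxy)-2,6,9,9-tetramethyldeca-2,6-diene
Conditions: CBr4, PPh3, CH2Cl2, 0 °C; used without storage
Reagents that add atoms: carbon tetrabromide, BrC(Br)(Br)Br
Why: Appel bromination converts the primary allylic alcohol to the bromide by SN2 displacement of the oxyphosphonium ion at 0 °C, which keeps the E geometry and the position of the double bond.

Step 10
Reactants: 14 (2E,5R,6E,8R)-1-bromo-8,10-bis(tert-butyldimethylsilyloxy)-5-(4-methoxybenzyloxy)-2,6,9,9-tetramethyldeca-2,6-diene; 15 2-(phenylsulfonyl)ethanol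
Product: 16 (4E,7R,8E,10R)-10,12-bis(tert-butyldimethylsilyloxy)-7-(4-methoxybenzyloxy)-4,8,11,11-tetramethyl-2-(phenylsulfonyl)dodeca-4,8-dien-1-ol (C2 epimers; C2 is ring C10)
Conditions: 15 (2 equiv), n-BuLi (4 equiv), THF/DMPU, −78 to −20 °C; then 14, −78 to 0 °C
Reagents that add atoms: none
Why: Alkylation of the O,C-dilithiated β-hydroxy sulfone occurs at carbon by SN2 attack on the primary allylic bromide, the oxido group being unable to leave, so C9 and C10 arrive together and the new C10 centre, formed unselectively, is of no consequence.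

Step 11
Reactants: 16 (4E,7R,8E,10R)-10,12-bis(tert-butyldimethylsilyloxy)-7-(4-methoxybenzyloxy)-4,8,11,11-tetramethyl-2-(phenylsulfonyl)dodeca-4,8-dien-1-ol
Product: 18 (4E,7R,8E,10R)-10,12-bis(tert-butyldimethylsilyloxy)-7-(4-methoxybenzyloxy)-4,8,11,11-tetramethyl-2-(phenylsulfonyl)dodeca-1,4,8-triene, via primary mesylate 17 (not isolated)
Conditions: MsCl, Et3N (excess), CH2Cl2, 0 °C to rt
Reagents that add atoms: none
Why: Mesylation of the primary alcohol followed by E1cB elimination through the sulfonyl-stabilized carbanion gives the 2-sulfonyl-1-alkene, and triethylamine is too weak a base to move the new double bond into conjugation with C1=C2.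

Step 12
Reactants: 18 (4E,7R,8E,10R)-10,12-bis(tert-butyldimethylsilyloxy)-7-(4-methoxybenzyloxy)-4,8,11,11-tetramethyl-2-(phenylsulfonyl)dodeca-1,4,8-triene
Product: 19 (3R,4E,6R,8E)-3-(tert-butyldimethylsilyloxy)-6-(4-methoxybenzyloxy)-2,2,5,9-tetramethyl-11-(phenylsulfonyl)dodeca-4,8,11-trien-1-ol
Conditions: HF·pyridine, pyridine, THF, 0 °C
Reagents that add atoms: none
Why: Buffered HF·pyridine cleaves the primary silyl ether far faster than the secondary one that is shielded by the quaternary C8 and the alkene, a selective desilylation under non-basic conditions that the vinyl sulfone tolerates.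

Step 13
Reactants: 19 (3R,4E,6R,8E)-3-(tert-butyldimethylsilyloxy)-6-(4-methoxybenzyloxy)-2,2,5,9-tetramethyl-11-(phenylsulfonyl)dodeca-4,8,11-trien-1-ol
Product: 21 (3R,4E,6R,8E)-3-(tert-butyldimethylsilyloxy)-6-(4-methoxybenzyloxy)-2,2,5,9-tetramethyl-11-(phenylsulfonyl)dodeca-4,8,11-trienoic acid, via neopentyl aldehyde 20 (not isolated)
Conditions: TEMPO (cat.), PhI(OAc)2, CH2Cl2, rt; then t-BuOH, 2-methyl-2-butene, NaClO2, NaH2PO4, H2O, 0 °C to rt
Reagents that add atoms: sodium chlorite, [Na+].[O-]Cl=O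
Why: Oxoammonium (TEMPO) oxidation to the non-enolizable neopentyl aldehyde and Pinnick chlorite oxidation in the same flask give the acid under neutral to weakly acidic conditions, with 2-methyl-2-butene scavenging hypochlorite to protect the alkenes.

Step 14
Reactants: 21 (3R,4E,6R,8E)-3-(tert-butyldimethylsilyloxy)-6-(4-methoxybenzyloxy)-2,2,5,9-tetramethyl-11-(phenylsulfonyl)dodeca-4,8,11-trienoic acid
Product: 22 1,3-dioxoisoindolin-2-yl (3R,4E,6R,8E)-3-(tert-butyldimethylsilyloxy)-6-(4-methoxybenzyloxy)-2,2,5,9-tetramethyl-11-(phenylsulfonyl)dodeca-4,8,11-trienoate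
Conditions: N-hydroxyphthalimide, DIC, DMAP (cat.), CH2Cl2, 0 °C to rt
Reagents that add atoms: N-hydroxyphthalimide, O=C1c2ccccc2C(=O)N1O
Why: Steglich-type carbodiimide coupling with catalytic DMAP acylates N-hydroxyphthalimide even with an α-quaternary acid and gives the redox-active ester under neutral conditions.

Step 15
Reactants: 22 1,3-dioxoisoindolin-2-yl (3R,4E,6R,8E)-3-(tert-butyldimethylsilyloxy)-6-(4-methoxybenzyloxy)-2,2,5,9-tetramethyl-11-(phenylsulfonyl)dodeca-4,8,11-trienoate
Product: 23 (1E,4R,5E,7R)-7-(tert-butyldimethylsilyloxy)-4-(4-methoxybenzyloxy)-1,5,8,8-tetramethyl-10-(phenylsulfonyl)cycloundeca-1,5-diene (C10 epimers)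
Conditions: Ru(bpy)3(PF6)2 (2 mol%), Hantzsch ester (1.5 equiv), i-Pr2NEt·HBF4 (1 equiv), degassed CH2Cl2, 450 nm LEDs, rt; 22 and Hantzsch ester added together over 10 h, final 1 mM
Reagents that add atoms: none
Why: Proposed new method: the photoexcited ruthenium complex is reduced by the Hantzsch ester and passes an electron to the N-acyloxyphthalimide, whose radical anion loses phthalimide anion and CO2 to leave the nucleophilic tertiary radical at C8. This radical adds to the unsubstituted terminus C9 of the electron-poor 2-sulfonyl alkene, forming C8–C9 and the eleven-membered ring by 11-endo-trig closure, and the α-sulfonyl radical at C10 is then quenched by hydrogen-atom (or electron and proton) transfer from the dihydropyridine. The closest known reaction type is the intermolecular decarboxylative Giese addition of tertiary radicals from N-acyloxyphthalimides to vinyl sulfones and acrylates, together with endo radical macrocyclization onto acrylates in larger rings. The only new stereocentre, C10, is formed without control as both epimers and is erased in step 16, and C4 and C7 are not involved. The step needs cyclization to outrun hydrogen capture and attack at C9 only: polarity matching and the alkyl substituent on C10 direct the radical to C9, the E C5=C6 bond rules out 7- or 8-membered closure onto C1=C2 (a trans cycloalkene) and stiffens the chain, and slow co-addition at high dilution keeps hydrogen donor and substrate scarce. The ammonium salt keeps the medium non-basic, so the skipped 2-sulfonyl diene does not isomerize.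

Step 16
Reactants: 23 (1E,4R,5E,7R)-7-(tert-butyldimethylsilyloxy)-4-(4-methoxybenzyloxy)-1,5,8,8-tetramethyl-10-(phenylsulfonyl)cycloundeca-1,5-diene
Product: 24 (1E,4R,5E,7R)-7-(tert-butyldimethylsilyloxy)-4-(4-methoxybenzyloxy)-1,5,8,8-tetramethylcycloundeca-1,5-diene
Conditions: 5% Na/Hg, Na2HPO4, MeOH/THF, −20 to 0 °C
Reagents that add atoms: none
Why: Reductive desulfonylation by electron transfer from sodium amalgam cleaves the C10–S bond and protonates the resulting carbanion, erasing the C10 centre, while no β-leaving group is present and a transannular radical closure would place the E C1=C2 bond in a seven- or eight-membered ring.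

Step 17
Reactants: 24 (1E,4R,5E,7R)-7-(tert-butyldimethylsilyloxy)-4-(4-methoxybenzyloxy)-1,5,8,8-tetramethylcycloundeca-1,5-diene
Product: 25 (1E,4R,5E,7R)-7-(tert-butyldimethylsilyloxy)-1,5,8,8-tetramethylcycloundeca-1,5-dien-4-ol (ring numbering of the overview)
Conditions: DDQ, CH2Cl2/pH 7 buffer, 0 °C
Reagents that add atoms: none
Why: Oxidative cleavage of the 4-methoxybenzyl ether by DDQ (hydride abstraction, then hydrolysis of the hemiacetal) frees O4 while the silyl ether and the alkenes stay intact.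

Step 18
Reactants: 26 4-hydroxybenzoic acid
Product: 28 4-(tert-butyldimethylsilyloxy)benzoic acid, via bis-silylated silyl ester 27 (not isolated)
Conditions: TBSCl, imidazole, DMF, rt; then AcOH/THF/H2O
Reagents that add atoms: tert-butyldimethylsilyl chloride, CC(C)(C)[Si](C)(C)Cl
Why: Silylation of both the phenol and the acid followed by selective hydrolysis of the labile silyl ester gives the phenol-protected acid.

Step 19
Reactants: 25 (1E,4R,5E,7R)-7-(tert-butyldimethylsilyloxy)-1,5,8,8-tetramethylcycloundeca-1,5-dien-4-ol; 28 4-(tert-butyldimethylsilyloxy)benzoic acid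
Product: 29 (1E,4R,5E,7R)-7-(tert-butyldimethylsilyloxy)-1,5,8,8-tetramethylcycloundeca-1,5-dien-4-yl 4-(tert-butyldimethylsilyloxy)benzoate
Conditions: EDC·HCl, DMAP, CH2Cl2, rt
Reagents that add atoms: none
Why: Steglich esterification acylates O4 through the acylpyridinium ion without breaking the C4–O bond, so the R configuration is retained.

Step 20
Reactants: 29 (1E,4R,5E,7R)-7-(tert-butyldimethylsilyloxy)-1,5,8,8-tetramethylcycloundeca-1,5-dien-4-yl 4-(tert-butyldimethylsilyloxy)benzoate
Product: 30 (1E,4R,5E,7R)-7-hydroxy-1,5,8,8-tetramethylcycloundeca-1,5-dien-4-yl 4-hydroxybenzoate (CNP0264320.1)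
Conditions: HF·pyridine (excess), THF, 0 °C to rt
Reagents that add atoms: none
Why: Fluoride-induced desilylation removes the aryl and the hindered allylic silyl ether in one operation, and neither acyl migration (the two oxygens lie across an E alkene) nor ester cleavage is expected under these non-basic conditions.

**Compound list**

1 | (S)-pantolactone, (3S)-3-hydroxy-4,4-dimethyloxolan-2-one | CC1(C)COC(=O)[C@H]1O | starting material
2 | (2S)-2,4-dihydroxy-N-methoxy-N,3,3-trimethylbutanamide | CON(C)C(=O)[C@@H](O)C(C)(C)CO | intermediate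
3 | (2S)-2,4-bis(tert-butyldimethylsilyloxy)-N-methoxy-N,3,3-trimethylbutanamide | CON(C)C(=O)[C@@H](O[Si](C)(C)C(C)(C)C)C(C)(C)CO[Si](C)(C)C(C)(C)C | intermediate
4 | (2S)-2,4-bis(tert-butyldimethylsilyloxy)-3,3-dimethylbutanal | O=C[C@@H](O[Si](C)(C)C(C)(C)C)C(C)(C)CO[Si](C)(C)C(C)(C)C | intermediate
5 | 2-(triphenylphosphoranylidene)propanal | CC(C=O)=P(c1ccccc1)(c1ccccc1)c1ccccc1 | starting material
6 | (2E,4R)-4,6-bis(tert-butyldimethylsilyloxy)-2,5,5-trimethylhex-2-enal | O=C/C(C)=C/[C@@H](O[Si](C)(C)C(C)(C)C)C(C)(C)CO[Si](C)(C)C(C)(C)C | intermediate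
7 | (+)-B-allyldiisopinocampheylborane (from (−)-α-pinene) | C=CCB([C@H]1C[C@H]2C[C@@H]([C@@H]1C)C2(C)C)[C@H]1C[C@H]2C[C@@H]([C@@H]1C)C2(C)C | starting material
8 | diisopinocampheylborinate ester of 9 (not isolated) | C=CC[C@@H](OB([C@H]1C[C@H]2C[C@@H]([C@@H]1C)C2(C)C)[C@H]1C[C@H]2C[C@@H]([C@@H]1C)C2(C)C)/C(C)=C/[C@@H](O[Si](C)(C)C(C)(C)C)C(C)(C)CO[Si](C)(C)C(C)(C)C | intermediate
9 | (4R,5E,7R)-7,9-bis(tert-butyldimethylsilyloxy)-5,8,8-trimethylnona-1,5-dien-4-ol | C=CC[C@@H](O)/C(C)=C/[C@@H](O[Si](C)(C)C(C)(C)C)C(C)(C)CO[Si](C)(C)C(C)(C)C | intermediate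
10 | (4R,5E,7R)-7,9-bis(tert-butyldimethylsilyloxy)-4-(4-methoxybenzyloxy)-5,8,8-trimethylnona-1,5-diene | C=CC[C@@H](OCc1ccc(OC)cc1)/C(C)=C/[C@@H](O[Si](C)(C)C(C)(C)C)C(C)(C)CO[Si](C)(C)C(C)(C)C | intermediate
11 | methacrolein (2-methylprop-2-enal) | C=C(C)C=O | starting material
12 | (2E,5R,6E,8R)-8,10-bis(tert-butyldimethylsilyloxy)-5-(4-methoxybenzyloxy)-2,6,9,9-tetramethyldeca-2,6-dienal | O=C/C(C)=C/C[C@@H](OCc1ccc(OC)cc1)/C(C)=C/[C@@H](O[Si](C)(C)C(C)(C)C)C(C)(C)CO[Si](C)(C)C(C)(C)C | intermediate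
13 | (2E,5R,6E,8R)-8,10-bis(tert-butyldimethylsilyloxy)-5-(4-methoxybenzyloxy)-2,6,9,9-tetramethyldeca-2,6-dien-1-ol | OC/C(C)=C/C[C@@H](OCc1ccc(OC)cc1)/C(C)=C/[C@@H](O[Si](C)(C)C(C)(C)C)C(C)(C)CO[Si](C)(C)C(C)(C)C | intermediate
14 | (2E,5R,6E,8R)-1-bromo-8,10-bis(tert-butyldimethylsilyloxy)-5-(4-methoxybenzyloxy)-2,6,9,9-tetramethyldeca-2,6-diene | BrC/C(C)=C/C[C@@H](OCc1ccc(OC)cc1)/C(C)=C/[C@@H](O[Si](C)(C)C(C)(C)C)C(C)(C)CO[Si](C)(C)C(C)(C)C | intermediate
15 | 2-(phenylsulfonyl)ethanol | OCCS(=O)(=O)c1ccccc1 | starting material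
16 | (4E,7R,8E,10R)-10,12-bis(tert-butyldimethylsilyloxy)-7-(4-methoxybenzyloxy)-4,8,11,11-tetramethyl-2-(phenylsulfonyl)dodeca-4,8-dien-1-ol (C2 epimers) | OCC(S(=O)(=O)c1ccccc1)C/C(C)=C/C[C@@H](OCc1ccc(OC)cc1)/C(C)=C/[C@@H](O[Si](C)(C)C(C)(C)C)C(C)(C)CO[Si](C)(C)C(C)(C)C | intermediate
17 | methanesulfonate of 16 (not isolated) | CS(=O)(=O)OCC(S(=O)(=O)c1ccccc1)C/C(C)=C/C[C@@H](OCc1ccc(OC)cc1)/C(C)=C/[C@@H](O[Si](C)(C)C(C)(C)C)C(C)(C)CO[Si](C)(C)C(C)(C)C | intermediate
18 | (4E,7R,8E,10R)-10,12-bis(tert-butyldimethylsilyloxy)-7-(4-methoxybenzyloxy)-4,8,11,11-tetramethyl-2-(phenylsulfonyl)dodeca-1,4,8-triene | C=C(S(=O)(=O)c1ccccc1)C/C(C)=C/C[C@@H](OCc1ccc(OC)cc1)/C(C)=C/[C@@H](O[Si](C)(C)C(C)(C)C)C(C)(C)CO[Si](C)(C)C(C)(C)C | intermediate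
19 | (3R,4E,6R,8E)-3-(tert-butyldimethylsilyloxy)-6-(4-methoxybenzyloxy)-2,2,5,9-tetramethyl-11-(phenylsulfonyl)dodeca-4,8,11-trien-1-ol | C=C(S(=O)(=O)c1ccccc1)C/C(C)=C/C[C@@H](OCc1ccc(OC)cc1)/C(C)=C/[C@@H](O[Si](C)(C)C(C)(C)C)C(C)(C)CO | intermediate
20 | (3R,4E,6R,8E)-3-(tert-butyldimethylsilyloxy)-6-(4-methoxybenzyloxy)-2,2,5,9-tetramethyl-11-(phenylsulfonyl)dodeca-4,8,11-trienal (not isolated) | C=C(S(=O)(=O)c1ccccc1)C/C(C)=C/C[C@@H](OCc1ccc(OC)cc1)/C(C)=C/[C@@H](O[Si](C)(C)C(C)(C)C)C(C)(C)C=O | intermediate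
21 | (3R,4E,6R,8E)-3-(tert-butyldimethylsilyloxy)-6-(4-methoxybenzyloxy)-2,2,5,9-tetramethyl-11-(phenylsulfonyl)dodeca-4,8,11-trienoic acid | C=C(S(=O)(=O)c1ccccc1)C/C(C)=C/C[C@@H](OCc1ccc(OC)cc1)/C(C)=C/[C@@H](O[Si](C)(C)C(C)(C)C)C(C)(C)C(=O)O | intermediate
22 | N-acyloxyphthalimide of 21 (cyclization substrate) | C=C(S(=O)(=O)c1ccccc1)C/C(C)=C/C[C@@H](OCc1ccc(OC)cc1)/C(C)=C/[C@@H](O[Si](C)(C)C(C)(C)C)C(C)(C)C(=O)ON1C(=O)c2ccccc2C1=O | intermediate
23 | (1E,4R,5E,7R)-7-(tert-butyldimethylsilyloxy)-4-(4-methoxybenzyloxy)-1,5,8,8-tetramethyl-10-(phenylsulfonyl)cycloundeca-1,5-diene (C10 epimers) | C/C1=C\C[C@@H](OCc2ccc(OC)cc2)/C(C)=C/[C@@H](O[Si](C)(C)C(C)(C)C)C(C)(C)CC(S(=O)(=O)c2ccccc2)C1 | intermediate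
24 | (1E,4R,5E,7R)-7-(tert-butyldimethylsilyloxy)-4-(4-methoxybenzyloxy)-1,5,8,8-tetramethylcycloundeca-1,5-diene | C/C1=C\C[C@@H](OCc2ccc(OC)cc2)/C(C)=C/[C@@H](O[Si](C)(C)C(C)(C)C)C(C)(C)CCC1 | intermediate
25 | (1E,4R,5E,7R)-7-(tert-butyldimethylsilyloxy)-1,5,8,8-tetramethylcycloundeca-1,5-dien-4-ol | C/C1=C\C[C@@H](O)/C(C)=C/[C@@H](O[Si](C)(C)C(C)(C)C)C(C)(C)CCC1 | intermediate
26 | 4-hydroxybenzoic acid | O=C(O)c1ccc(O)cc1 | starting material
27 | tert-butyldimethylsilyl 4-(tert-butyldimethylsilyloxy)benzoate (not isolated) | CC(C)(C)[Si](C)(C)OC(=O)c1ccc(O[Si](C)(C)C(C)(C)C)cc1 | intermediate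
28 | 4-(tert-butyldimethylsilyloxy)benzoic acid | CC(C)(C)[Si](C)(C)Oc1ccc(C(=O)O)cc1 | intermediate
29 | (1E,4R,5E,7R)-7-(tert-butyldimethylsilyloxy)-1,5,8,8-tetramethylcycloundeca-1,5-dien-4-yl 4-(tert-butyldimethylsilyloxy)benzoate | C/C1=C\C[C@@H](OC(=O)c2ccc(O[Si](C)(C)C(C)(C)C)cc2)/C(C)=C/[C@@H](O[Si](C)(C)C(C)(C)C)C(C)(C)CCC1 | intermediate
30 | (1E,4R,5E,7R)-7-hydroxy-1,5,8,8-tetramethylcycloundeca-1,5-dien-4-yl 4-hydroxybenzoate | C/C1=C\C[C@@H](OC(=O)c2ccc(O)cc2)/C(C)=C/[C@@H](O)C(C)(C)CCC1 | target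

**Step count**

Total step count: 20. Longest linear sequence: 19 steps (steps 1–17, 19 and 20, from (S)-pantolactone); step 18 is a one-step side branch.

**Steps most likely to fail**

1. Step 15. The ring closure may lose to hydrogen capture by the C8 radical before it cyclizes, to a 1,5-hydrogen shift from the C5 methyl group, to reversible 3-exo attack on C5=C6 followed by vinyl migration, or to oligomerization. The fallback uses known chemistry and moves the ring-closing bond to C10–C11. It sets out from 10. Buffered HF·pyridine frees the neopentyl hydroxyl to give the primary alcohol F1, and Dess–Martin oxidation gives the non-enolizable aldehyde F2. Horner–Wadsworth–Emmons reaction with diethyl (phenylsulfonyl)methylphosphonate and NaH gives the E vinyl sulfone F3, in which the former carboxyl carbon is kept as C9. NaBH4 in EtOH reduces it by conjugate hydride addition to the saturated sulfone F4. Cross-metathesis with methacrolein (enal F5), Luche reduction (allylic alcohol F6) and CBr4/PPh3 (allylic bromide F7) follow as in steps 7–9. Slow addition of F7 to KN(SiMe3)2 in THF at high dilution should close the ring by intramolecular alkylation of the sulfonyl-stabilized C10 carbanion with the C11 allylic bromide, a known way to eleven-membered humulane rings. The fallback comes back to the route at 23.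

2. Step 10. Proton transfer from the mono-alkylated product to unreacted dianion may cause double alkylation, or the poorly soluble dilithio species may react sluggishly and let the allylic bromide decompose. The fallback sets out from 14 and separates the two carbon–carbon bond formations. Lithiated methyl phenyl sulfone (n-BuLi, THF, −78 °C, excess) is alkylated to the homoallylic sulfone F8. A second deprotonation with n-BuLi and trapping with paraformaldehyde installs C9 as the hydroxymethyl group. The fallback comes back to the route at 16.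

3. Step 7. Slow turnover at the alkene next to the bulky ether, homodimerization of 10, or loss of catalyst to methacrolein oligomers may stall the cross-metathesis. The fallback sets out from 10 and replaces metathesis by oxidative cleavage and olefination. OsO4 (cat.) with N-methylmorpholine N-oxide dihydroxylates the unhindered terminal alkene in preference to the shielded C5=C6 bond and gives the diol F9. NaIO4 cleaves it to the β-alkoxy aldehyde F10. Wittig reaction with ylide 5 in toluene then gives the E enal. The fallback comes back to the route at 12.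

**Further compounds**

F1 | step 15 | (3R,4E,6R)-3-(tert-butyldimethylsilyloxy)-6-(4-methoxybenzyloxy)-2,2,5-trimethylnona-4,8-dien-1-ol | C=CC[C@@H](OCc1ccc(OC)cc1)/C(C)=C/[C@@H](O[Si](C)(C)C(C)(C)C)C(C)(C)CO
F2 | step 15 | (3R,4E,6R)-3-(tert-butyldimethylsilyloxy)-6-(4-methoxybenzyloxy)-2,2,5-trimethylnona-4,8-dienal | C=CC[C@@H](OCc1ccc(OC)cc1)/C(C)=C/[C@@H](O[Si](C)(C)C(C)(C)C)C(C)(C)C=O
F3 | step 15 | E vinyl sulfone from F2 (C8–C9H=C10H–SO2Ph; O7 silyl, O4 PMB, allyl on C4) | C=CC[C@@H](OCc1ccc(OC)cc1)/C(C)=C/[C@@H](O[Si](C)(C)C(C)(C)C)C(C)(C)/C=C/S(=O)(=O)c1ccccc1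
F4 | step 15 | saturated sulfone from F3 (C8–C9H2–C10H2–SO2Ph) | C=CC[C@@H](OCc1ccc(OC)cc1)/C(C)=C/[C@@H](O[Si](C)(C)C(C)(C)C)C(C)(C)CCS(=O)(=O)c1ccccc1
F5 | step 15 | E enal from F4 (C11 aldehyde on C1=C2, sulfone on C10) | O=C/C(C)=C/C[C@@H](OCc1ccc(OC)cc1)/C(C)=C/[C@@H](O[Si](C)(C)C(C)(C)C)C(C)(C)CCS(=O)(=O)c1ccccc1
F6 | step 15 | allylic alcohol from F5 (C11 hydroxymethyl) | OC/C(C)=C/C[C@@H](OCc1ccc(OC)cc1)/C(C)=C/[C@@H](O[Si](C)(C)C(C)(C)C)C(C)(C)CCS(=O)(=O)c1ccccc1
F7 | step 15 | allylic bromide from F6 (C11 bromomethyl, sulfone on C10) | BrC/C(C)=C/C[C@@H](OCc1ccc(OC)cc1)/C(C)=C/[C@@H](O[Si](C)(C)C(C)(C)C)C(C)(C)CCS(=O)(=O)c1ccccc1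
F8 | step 10 | homoallylic phenyl sulfone from 14 (PhSO2–C10H2–C11H2 on C1; O7 and neopentyl O silyl, O4 PMB) | O=S(=O)(CC/C(C)=C/C[C@@H](OCc1ccc(OC)cc1)/C(C)=C/[C@@H](O[Si](C)(C)C(C)(C)C)C(C)(C)CO[Si](C)(C)C(C)(C)C)c1ccccc1
F9 | step 7 | terminal 1,2-diol from 10 (epimers at the new carbinol) | OCC(O)C[C@@H](OCc1ccc(OC)cc1)/C(C)=C/[C@@H](O[Si](C)(C)C(C)(C)C)C(C)(C)CO[Si](C)(C)C(C)(C)C
F10 | step 7 | (3R,4E,6R)-6,8-bis(tert-butyldimethylsilyloxy)-3-(4-methoxybenzyloxy)-4,7,7-trimethyloct-4-enal | O=CC[C@@H](OCc1ccc(OC)cc1)/C(C)=C/[C@@H](O[Si](C)(C)C(C)(C)C)C(C)(C)CO[Si](C)(C)C(C)(C)C
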